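## Structural features

The target 15 is a depside. Two benzene rings are joined only by an ester whose carbonyl carbon hangs on C1' of ring B and whose oxygen is the phenolic oxygen on C4 of ring A. Ring A is a methyl salicylate (CO2Me on C1, OH on C2) with a 2-oxononyl chain on C6. Ring B is a 2',4'-dihydroxybenzoyl unit with the same chain on C6'. There is no stereocentre and no further ring, so every problem is one of chemo- and regioselectivity.

The fragile parts are the aryl ester (cleaved by hydroxide, alkoxide or amines) and the two ArCH2C(=O) units. Their doubly activated methylene groups sit ortho to an ester and can close onto it through the enol oxygen (isocoumarin) or the far alpha-carbon (naphthol). A free 2-(2-oxoalkyl)benzoic acid of ring B would also collapse to a lactol.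

The real difficulty is the depside ester. The ring B carbonyl is flanked by C2'-O and C6'-CH2, so substitution at that acyl carbon is slow, and ring A offers two phenolic oxygens. The key step uses the fact that C4 is the only ring A carbon whose two neighbours (C3 and C5) both carry hydrogen. Sterically governed C-H borylation marks that carbon, and copper then joins it to the carboxylate oxygen of ring B.

## Logic of the disconnections

15 back to 14: the three O-CH2OMe bonds and the four C-O bonds of the two dioxolanes are the last bonds to be broken. All five masks are acetals, so one acidic hydrolysis should remove them together. The demand is that the acid leaves both esters alone and does not trigger enol-lactonization.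

14 back to 8 and 13: the cut is the C4-O bond of ring A, not the acyl C-O bond. This turns the crowded ring B carboxyl into the nucleophile, so nothing has to attack its carbonyl carbon. It gives two monocyclic benzoates of similar size. The forward step must form the aryl C-O bond faster than boron is lost, in a medium that never becomes strongly acidic.

8 back to 5 and 6 (through 7): the cut is the C4-B bond. Steric control places boron at C4 without any halogen or extra oxygen on the arene. The forward step needs a catalyst that ignores C3-H and C5-H and tolerates the acetals, and a pinacol removal that is not acidic.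

13 back to 12: the acid is carried as its methyl ester through the organolithium and acetalization steps. The forward hydrolysis must attack a doubly ortho-substituted ester, which calls for forcing base; the acetals tolerate that.

5 back to 4, and 12 back to 11: the dioxolane C-O bonds are cut. The ketone has to be masked before the free acid of ring B exists, and before the benzylic CH2 of ring A meets iridium, copper and air. The forward acetalization must spare the aryl methoxymethyl ethers.

4 back to 2 and 3, and 11 back to 10 and 3: the cut is the benzylic CH2-C(=O) bond. The methyl group ortho to the ester is acidic enough for lateral lithiation, and 3 serves both rings. The forward step must stop at the ketone and avoid self-condensation of the toluate.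

2 back to 1, and 10 back to 9: the O-CH2 bonds of the methoxymethyl ethers are cut. The group has no arene C-H to be borylated, survives amide bases and hydroxide, and leaves in the final acid step.

## Other disconnections considered

Alternative 1: Ring A is cut at C1-C6 and C3-C4. In the forward step, methyl acetoacetate A2 adds under alkoxide base to methyl (E)-4-(2-heptyl-1,3-dioxolan-2-yl)but-2-enoate A1 (Michael addition), and the acetoacetate methyl then closes onto the enoate ester (Claisen). The product is the dihydroresorcylate A3, which is later dehydrogenated to the resorcylate A4.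
- In its favour: the inputs are cheap and acyclic, no cryogenic organolithium or iridium is needed, and the oxygen pattern is fixed by construction. The two stereocentres of A3 do not matter because aromatization removes them.
- Against it: the gamma-CH2 of A1 lies between the enoate and the ketal carbon. Alkoxide can deconjugate the alkene or open the dioxolane by E1cB elimination before the Michael addition. The aromatization must also spare the ketal.
- Comparison: A4 carries a free 4-OH, so the depside bond would have to be made by acylation with 13 at the crowded carbonyl. The chosen plan avoids exactly that mechanism. A1 itself needs about four steps, so ring A arrives later than 5 does. On reagent cost and freedom from precious metals the alternative is the better. On regiochemical certainty of the ring pattern it is the equal.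

Alternative 2: Ring A is cut at the C6-CH2 bond and the C1-carbonyl bond. Fluoride releases 3,5-bis(benzyloxy)benzyne from the silyl triflate A5. The aryne inserts into a C-CO2Me bond of dimethyl malonate A6 and gives the homophthalate A7.
- In its favour: two C-C bonds form in one operation near room temperature. The 3-alkoxy group of the aryne steers the carbon nucleophile to the distal carbon, so the ester lands next to oxygen as required. On regiocontrol this equals the chosen plan, and it is better in avoiding strong base.
- Against it: A7 carries CH2CO2Me where the 2-oxononyl chain belongs. Selective hydrolysis of the aliphatic ester, activation and addition of a heptyl organometallic add about three steps next to an ester that invites cyclization. A5 is itself a multistep compound. Malonates are less suited to this insertion than beta-keto esters, because simple alpha-arylation competes.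
- Comparison: after hydrogenolysis the 4-OH would again be acylated at the hindered acyl carbon of 13. The alternative is therefore longer and falls back on the weaker depside-forming mechanism.

Alternative 3: Ring B is cut at C1'-C2' and C5'-C6'. The ring A aryl ynoate A8 and the diene A9 combine in a [4+2] cycloaddition. The nucleophilic CH2 terminus of A9 bonds to the beta-carbon of the ynoate, and the adduct loses one methoxy group as its alcohol to give the depside A10.
- In its favour: the ester is made on an unhindered alkynoic acid before ring B exists. Like the chosen plan, it never attacks a crowded benzoyl carbon, so it is the equal on that central point. Ring B appears with its 4'-OH free.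
- Against it: A8 still needs the C4 phenol of ring A, which would come from oxidation of 8, so the borylation is not saved. The propargylic CH2 of A8 can isomerize to an allene. A beta-alkyl ynoate is a sluggish dienophile toward a hydrolytically labile diene. A10 carries two aryl methyl ethers whose late cleavage by a boron halide endangers the depside ester.
- Comparison: more steps and a riskier endgame than the single acetal hydrolysis of the chosen plan.

Key step: step 9

Remark on the chemistry: 1, 3, 6 and 9 are taken as commercial. All structures were rechecked atom by atom against the target and needed no correction (octanoyl, eight carbons, plus the benzylic carbon gives the nine-carbon 2-oxononyl chain; the target is achiral).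

Design points tightened in this route: the acetalization is run under aprotic silyl triflate catalysis so the methoxymethyl ethers survive, acid 13 is liberated cold and used at once, and the copper coupling is buffered with 2,6-lutidine so that triflic acid cannot strip the acetals.

## Route

Step 1
Reactants: 1 methyl 2-hydroxy-6-methylbenzoate
Product: 2 methyl 2-(methoxymethoxy)-6-methylbenzoate
Conditions: NaH, DMF, 0 °C; MOMCl, 0 °C to rt
Reagents that add atoms: chloromethyl methyl ether, COCCl
Why: Williamson-type O-alkylation; NaH breaks the chelate of the salicylate OH and the phenoxide displaces chloride. The methoxymethyl ether has no arene C-H to be borylated later and withstands amide base and hydroxide.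

Step 2
Reactants: 2 methyl 2-(methoxymethoxy)-6-methylbenzoate; 3 N-methoxy-N-methyloctanamide
Product: 4 methyl 2-(methoxymethoxy)-6-(2-oxononyl)benzoate
Conditions: LiN(iPr)2 (2.2 equiv), THF, -78 °C; then 3, -78 to -40 °C; aq. NH4Cl
Reagents that add atoms: none
Why: Lateral lithiation of an ortho-toluate followed by C-acylation with a Weinreb amide. The chelated tetrahedral adduct prevents over-addition and keeps the acidic ketone masked until the quench, and the doubly ortho-substituted ester resists self-condensation.

Step 3
Reactants: 4 methyl 2-(methoxymethoxy)-6-(2-oxononyl)benzoate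
Product: 5 methyl 2-[(2-heptyl-1,3-dioxolan-2-yl)methyl]-6-(methoxymethoxy)benzoate
Conditions: TMSOCH2CH2OTMS, TMSOTf (cat.), CH2Cl2, -78 to -20 °C; pyridine quench
Reagents that add atoms: 1,2-bis(trimethylsilyloxy)ethane, C[Si](C)(C)OCCO[Si](C)(C)C
Why: Noyori dioxolanation, driven by formation of the disiloxane. The aprotic, cold conditions are chosen to spare the aryl methoxymethyl ether and to avoid acid- and heat-driven isocoumarin closure of the keto ester.

Step 4
Reactants: 5 methyl 2-[(2-heptyl-1,3-dioxolan-2-yl)methyl]-6-(methoxymethoxy)benzoate; 6 bis(pinacolato)diboron
Product: 8 [3-[(2-heptyl-1,3-dioxolan-2-yl)methyl]-4-(methoxycarbonyl)-5-(methoxymethoxy)phenyl]boronic acid, via pinacol boronate 7 (not isolated)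
Conditions: [Ir(OMe)(cod)]2 (1.5 mol %), 4,4'-di-tert-butyl-2,2'-bipyridine (3 mol %), 6 (1.0 equiv), THF, 60 °C; evaporate; NaIO4, NH4OAc, acetone/H2O, rt
Reagents that add atoms: water, O
Why: Iridium-catalysed aromatic C-H borylation under steric control; of the three ring C-H bonds only C4-H has no ortho substituent. Periodate then cleaves the pinacol oxidatively under near-neutral buffering, so the boronic acid is freed without acid.

Step 5
Reactants: 9 methyl 2,4-dihydroxy-6-methylbenzoate (methyl orsellinate)
Product: 10 methyl 2,4-bis(methoxymethoxy)-6-methylbenzoate
Conditions: NaH (2.6 equiv), DMF, 0 °C; MOMCl (2.6 equiv), 0 °C to rt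
Reagents that add atoms: chloromethyl methyl ether, COCCl
Why: Double Williamson-type O-alkylation as in step 1; the excess of base and electrophile ensures that the chelated 2-OH is also capped.

Step 6
Reactants: 10 methyl 2,4-bis(methoxymethoxy)-6-methylbenzoate; 3 N-methoxy-N-methyloctanamide
Product: 11 methyl 2,4-bis(methoxymethoxy)-6-(2-oxononyl)benzoate
Conditions: LiN(iPr)2 (2.2 equiv), THF, -78 °C; then 3, -78 to -40 °C; aq. NH4Cl
Reagents that add atoms: none
Why: The same lateral lithiation and Weinreb acylation as step 2, here on an orsellinate, which is a standard substrate for this reaction.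

Step 7
Reactants: 11 methyl 2,4-bis(methoxymethoxy)-6-(2-oxononyl)benzoate
Product: 12 methyl 2-[(2-heptyl-1,3-dioxolan-2-yl)methyl]-4,6-bis(methoxymethoxy)benzoate
Conditions: TMSOCH2CH2OTMS, TMSOTf (cat.), CH2Cl2, -78 to -20 °C; pyridine quench
Reagents that add atoms: 1,2-bis(trimethylsilyloxy)ethane, C[Si](C)(C)OCCO[Si](C)(C)C
Why: Noyori dioxolanation as in step 3. The ketal is essential here because the free keto acid of ring B would cyclize to a lactol or isocoumarin once the ester is hydrolysed.

Step 8
Reactants: 12 methyl 2-[(2-heptyl-1,3-dioxolan-2-yl)methyl]-4,6-bis(methoxymethoxy)benzoate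
Product: 13 2-[(2-heptyl-1,3-dioxolan-2-yl)methyl]-4,6-bis(methoxymethoxy)benzoic acid
Conditions: KOH (10 equiv), DMSO/H2O, 80 °C; then 1 M HCl to pH 4 at 0 °C, immediate extraction
Reagents that add atoms: potassium hydroxide, [K+].[OH-]
Why: Saponification (acyl-oxygen cleavage) of a hindered benzoate, which needs hot hydroxide in a dipolar solvent; all acetals are stable to base. The acid is liberated cold at pH 4 and used at once so that it cannot catalyse opening of its own ketal.

Step 9
Reactants: 8 [3-[(2-heptyl-1,3-dioxolan-2-yl)methyl]-4-(methoxycarbonyl)-5-(methoxymethoxy)phenyl]boronic acid; 13 2-[(2-heptyl-1,3-dioxolan-2-yl)methyl]-4,6-bis(methoxymethoxy)benzoic acid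
Product: 14 methyl 2-[(2-heptyl-1,3-dioxolan-2-yl)methyl]-4-({2-[(2-heptyl-1,3-dioxolan-2-yl)methyl]-4,6-bis(methoxymethoxy)benzoyl}oxy)-6-(methoxymethoxy)benzoate
Conditions: Cu(OTf)2 (50 mol %), urea (1 equiv), 2,6-lutidine (1.2 equiv), 13 (1.5 equiv), 4 Å MS, EtOAc, dry air, 60 °C
Reagents that add atoms: none
Why: This is a Chan-Lam-type oxidative C-O coupling of a benzoic acid with an arylboronic acid, a known reaction class. The carboxylate of 13 replaces triflate on divalent copper, the aryl group of 8 moves from boron to copper, and oxidation by a second divalent copper or by O2 gives a trivalent aryl copper carboxylate; C-O reductive elimination then releases 14 and monovalent copper, which air reoxidizes. No ring is closed and no stereocentre is formed. Site selectivity is settled before the step, since oxygen enters where boron sits, at C4 of ring A. The crowded carbonyl of ring B is never attacked, because the new bond is made to the unhindered arene carbon and a doubly ortho-substituted benzoate still binds copper well through oxygen. The selectivity needed is chemoselectivity: O-arylation must beat protodeboronation, hydroxylation of 8 by water and biaryl homocoupling. This is served by masking every phenol so that the carboxylate is the only oxygen nucleophile, by sieves and dry air, and by an excess of 13 that a bicarbonate wash recovers. 2,6-Lutidine takes up the triflic acid released at copper, so the methoxymethyl ethers and dioxolanes do not meet strong acid.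

Step 10
Reactants: 14 methyl 2-[(2-heptyl-1,3-dioxolan-2-yl)methyl]-4-({2-[(2-heptyl-1,3-dioxolan-2-yl)methyl]-4,6-bis(methoxymethoxy)benzoyl}oxy)-6-(methoxymethoxy)benzoate
Product: 15 methyl 4-{[2,4-dihydroxy-6-(2-oxononyl)benzoyl]oxy}-2-hydroxy-6-(2-oxononyl)benzoate
Conditions: 3 M aq. HCl/THF (1:4), 40 °C
Reagents that add atoms: water, O
Why: Acid-catalysed acetal hydrolysis removes the three methoxymethyl ethers and both dioxolanes in one operation. The two esters are doubly ortho-substituted and resist acid hydrolysis, and the moderate temperature is meant to keep enol-lactonization of the freed keto esters from starting.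

## Compound list

1 | methyl 2-hydroxy-6-methylbenzoate | COC(=O)c1c(C)cccc1O | starting material
2 | methyl 2-(methoxymethoxy)-6-methylbenzoate | COCOc1cccc(C)c1C(=O)OC | intermediate
3 | N-methoxy-N-methyloctanamide | CCCCCCCC(=O)N(C)OC | starting material
4 | methyl 2-(methoxymethoxy)-6-(2-oxononyl)benzoate | COCOc1cccc(CC(=O)CCCCCCC)c1C(=O)OC | intermediate
5 | methyl 2-[(2-heptyl-1,3-dioxolan-2-yl)methyl]-6-(methoxymethoxy)benzoate | COC(=O)c1c(OCOC)cccc1CC1(CCCCCCC)OCCO1 | intermediate
6 | bis(pinacolato)diboron | CC1(C)OB(OC1(C)C)B1OC(C)(C)C(C)(C)O1 | starting material
7 | methyl 2-[(2-heptyl-1,3-dioxolan-2-yl)methyl]-6-(methoxymethoxy)-4-(4,4,5,5-tetramethyl-1,3,2-dioxaborolan-2-yl)benzoate | COC(=O)c1c(OCOC)cc(B2OC(C)(C)C(C)(C)O2)cc1CC1(CCCCCCC)OCCO1 | intermediate (not isolated)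
8 | [3-[(2-heptyl-1,3-dioxolan-2-yl)methyl]-4-(methoxycarbonyl)-5-(methoxymethoxy)phenyl]boronic acid | COC(=O)c1c(OCOC)cc(B(O)O)cc1CC1(CCCCCCC)OCCO1 | intermediate
9 | methyl 2,4-dihydroxy-6-methylbenzoate (methyl orsellinate) | COC(=O)c1c(C)cc(O)cc1O | starting material
10 | methyl 2,4-bis(methoxymethoxy)-6-methylbenzoate | COCOc1cc(C)c(C(=O)OC)c(OCOC)c1 | intermediate
11 | methyl 2,4-bis(methoxymethoxy)-6-(2-oxononyl)benzoate | COCOc1cc(CC(=O)CCCCCCC)c(C(=O)OC)c(OCOC)c1 | intermediate
12 | methyl 2-[(2-heptyl-1,3-dioxolan-2-yl)methyl]-4,6-bis(methoxymethoxy)benzoate | COC(=O)c1c(OCOC)cc(OCOC)cc1CC1(CCCCCCC)OCCO1 | intermediate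
13 | 2-[(2-heptyl-1,3-dioxolan-2-yl)methyl]-4,6-bis(methoxymethoxy)benzoic acid | OC(=O)c1c(OCOC)cc(OCOC)cc1CC1(CCCCCCC)OCCO1 | intermediate
14 | methyl 2-[(2-heptyl-1,3-dioxolan-2-yl)methyl]-4-({2-[(2-heptyl-1,3-dioxolan-2-yl)methyl]-4,6-bis(methoxymethoxy)benzoyl}oxy)-6-(methoxymethoxy)benzoate | COC(=O)c1c(OCOC)cc(OC(=O)c2c(OCOC)cc(OCOC)cc2CC2(CCCCCCC)OCCO2)cc1CC1(CCCCCCC)OCCO1 | intermediate
15 | methyl 4-{[2,4-dihydroxy-6-(2-oxononyl)benzoyl]oxy}-2-hydroxy-6-(2-oxononyl)benzoate | CCCCCCCC(=O)Cc1cc(OC(=O)c2c(O)cc(O)cc2CC(=O)CCCCCCC)cc(O)c1C(=O)OC | target

## Step count and risk

Total: 10 steps. Longest linear sequence: 6 steps (steps 1 to 4, then 9 and 10; the ring B branch, steps 5 to 8, then 9 and 10, is equally long).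

Least certain steps:

Step 9 (key step). Transfer of the aryl group to a copper centre that carries a bulky benzoate may be slow. Protodeboronation, hydroxylation of the boronic acid by traces of water, or homocoupling could then consume 8 first, and insufficient buffering could cost acetals. The fallback sets out from 8 and returns at 14. Oxidation of 8 with H2O2 in buffered aqueous THF should give methyl 2-[(2-heptyl-1,3-dioxolan-2-yl)methyl]-4-hydroxy-6-(methoxymethoxy)benzoate F1. This phenol would be esterified with 13 by carbodiimide activation (DCC, catalytic DMAP, CH2Cl2), the classical depside esterification at the acyl carbon, which is slower but neutral.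

Step 3. The silyl triflate catalyst could remove the ortho methoxymethyl ether, or acetalization next to the substituted arene could stall. The fallback sets out from 4 and returns at 5. Conventional acetalization (ethylene glycol, TsOH, benzene, water separator) would be run without regard for the methoxymethyl group, giving methyl 2-[(2-heptyl-1,3-dioxolan-2-yl)methyl]-6-hydroxybenzoate F2. The phenol would then be capped again with NaH and MOMCl, which the ketal tolerates.

Step 7. The same risk applies, doubled by the second methoxymethyl ether. The fallback sets out from 11 and returns at 12. Forcing acetalization with ethylene glycol and TsOH should give methyl 2-[(2-heptyl-1,3-dioxolan-2-yl)methyl]-4,6-dihydroxybenzoate F3 (identical in structure to A4), which would be converted to 12 with NaH and MOMCl in excess.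

Step 4. The borylation itself is well founded. The weaker half is the pinacol removal: the periodate cleavage may stop short, and the polar boronic acid may be lost as boroxine or by protodeboronation on isolation. The fallback sets out from 7, isolated this time by filtration through silica, and returns at 8. Transesterification with diethanolamine in ether should precipitate methyl 4-(1,3,6,2-dioxazaborocan-2-yl)-2-[(2-heptyl-1,3-dioxolan-2-yl)methyl]-6-(methoxymethoxy)benzoate F4. This is collected by filtration and hydrolysed to 8 in a brief two-phase wash with cold dilute acid.

Step 8. Hydroxide attack at the doubly ortho-substituted carbonyl may be too slow, and prolonged heating in base could degrade material. The fallback sets out from 12 and returns at 13; no new compound is made (F0). The methyl group is removed by SN2 attack of NaSEt in DMF at 90 °C, which avoids the hindered carbonyl altogether.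

Step 10. The 4'-methoxymethyl ether is not assisted by a neighbouring carbonyl and may need more acid than the liberated keto esters tolerate, leading to enol-lactonization with loss of ring A phenol. The fallback sets out from 14 and returns at 15. Transketalization in wet acetone with catalytic pyridinium tosylate should give methyl 2-(methoxymethoxy)-4-{[2,4-bis(methoxymethoxy)-6-(2-oxononyl)benzoyl]oxy}-6-(2-oxononyl)benzoate F5. Its three methoxymethyl ethers would then be removed in minutes by ZnBr2 and propane-1-thiol in CH2Cl2 at room temperature.

## Further compounds

F1 | step 9 | methyl 2-[(2-heptyl-1,3-dioxolan-2-yl)methyl]-4-hydroxy-6-(methoxymethoxy)benzoate | COC(=O)c1c(OCOC)cc(O)cc1CC1(CCCCCCC)OCCO1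
F2 | step 3 | methyl 2-[(2-heptyl-1,3-dioxolan-2-yl)methyl]-6-hydroxybenzoate | COC(=O)c1c(O)cccc1CC1(CCCCCCC)OCCO1
F3 | step 7 | methyl 2-[(2-heptyl-1,3-dioxolan-2-yl)methyl]-4,6-dihydroxybenzoate | COC(=O)c1c(O)cc(O)cc1CC1(CCCCCCC)OCCO1
F4 | step 4 | methyl 4-(1,3,6,2-dioxazaborocan-2-yl)-2-[(2-heptyl-1,3-dioxolan-2-yl)methyl]-6-(methoxymethoxy)benzoate | COC(=O)c1c(OCOC)cc(B2OCCNCCO2)cc1CC1(CCCCCCC)OCCO1
F0 | step 8 | none | none
F5 | step 10 | methyl 2-(methoxymethoxy)-4-{[2,4-bis(methoxymethoxy)-6-(2-oxononyl)benzoyl]oxy}-6-(2-oxononyl)benzoate | COC(=O)c1c(OCOC)cc(OC(=O)c2c(OCOC)cc(OCOC)cc2CC(=O)CCCCCCC)cc1CC(=O)CCCCCCC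
A1 | alternative 1 | methyl (E)-4-(2-heptyl-1,3-dioxolan-2-yl)but-2-enoate | COC(=O)/C=C/CC1(CCCCCCC)OCCO1
A2 | alternative 1 | methyl acetoacetate | COC(=O)CC(C)=O
A3 | alternative 1 | methyl 6-[(2-heptyl-1,3-dioxolan-2-yl)methyl]-2,4-dioxocyclohexane-1-carboxylate (racemic, trans isomer drawn) | COC(=O)[C@H]1C(=O)CC(=O)C[C@@H]1CC1(CCCCCCC)OCCO1
A4 | alternative 1 | methyl 2-[(2-heptyl-1,3-dioxolan-2-yl)methyl]-4,6-dihydroxybenzoate | COC(=O)c1c(O)cc(O)cc1CC1(CCCCCCC)OCCO1
A5 | alternative 2 | 3,5-bis(benzyloxy)-2-(trimethylsilyl)phenyl trifluoromethanesulfonate | C[Si](C)(C)c1c(OCc2ccccc2)cc(OCc2ccccc2)cc1OS(=O)(=O)C(F)(F)F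
A6 | alternative 2 | dimethyl malonate | COC(=O)CC(=O)OC
A7 | alternative 2 | dimethyl 3,5-bis(benzyloxy)homophthalate | COC(=O)Cc1cc(OCc2ccccc2)cc(OCc2ccccc2)c1C(=O)OC
A8 | alternative 3 | methyl 2-[(2-heptyl-1,3-dioxolan-2-yl)methyl]-4-{[4-(2-heptyl-1,3-dioxolan-2-yl)but-2-ynoyl]oxy}-6-methoxybenzoate | COC(=O)c1c(OC)cc(OC(=O)C#CCC2(CCCCCCC)OCCO2)cc1CC1(CCCCCCC)OCCO1
A9 | alternative 3 | 1,1-dimethoxy-3-(trimethylsilyloxy)buta-1,3-diene | COC(OC)=CC(=C)O[Si](C)(C)C
A10 | alternative 3 | methyl 2-[(2-heptyl-1,3-dioxolan-2-yl)methyl]-4-({2-[(2-heptyl-1,3-dioxolan-2-yl)methyl]-4-hydroxy-6-methoxybenzoyl}oxy)-6-methoxybenzoate | COC(=O)c1c(OC)cc(OC(=O)c2c(OC)cc(O)cc2CC2(CCCCCCC)OCCO2)cc1CC1(CCCCCCC)OCCO1
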